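I would put the next 40 h into G, not into D and not into taking L out.

- larch: X 0.050 M; G 2.5 equiv; D 9.3 mol%; the very flask that is asked about, followed so far
- flask: X 0.050 M; G 2.50 equiv; D 9.3 mol%; time 20 h

larch run (percent of the X charged)

| time / h | L / % | X / % |
|---|---|---|
| 3.00 | 7.0 | 85.1 |
| 6.00 | 14.7 | 73.8 |
| 10.0 | 20.6 | 57.7 |
| 12.0 | 18.5 | 53.6 |
| 15.0 | 19.6 | 45.4 |

(scatter of a reading: 1 percentage point)

- beta: at 20 h add D, 50.0% of the amount charged, then wait 40 h
- alpha: change nothing and wait 40 h more
- theta: at 20 h take out 90% of the L then present, then wait 40 h
- gamma: at 20 h add G, 50.0% of the amount charged, then wait 40 h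

- what is taken out of L is counted as made
- additions bring no volume worth counting

- L, in percent of the X first charged, at 20 h
- what to do for the largest gain in L; "none" if nothing gains more than 2 percentage points (beta / alpha / theta / gamma / none)
- L present, with what was taken out counted in, in percent of the X first charged, after beta
- L present, with what was taken out counted in, in percent of the X first charged, after gamma

In the first hours of the larch run, X falls and L rises. By 3.00 h the flask has lost 14.9% of its X and holds 7.0% of L, so about half of the X gone has appeared as L.

In the middle, L climbs to 20.6% at 10.0 h, and X keeps its pace. Its first-order constant is 0.0506 /h up to 6.00 h and 0.0526 /h up to 15.0 h. X thus behaves as pseudo-first-order, and I see no sign that D is failing.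

At the end the two part. From 10.0 h to 15.0 h, X falls by 12 percentage points, far more than the 1 point that L moves, and that move is about one scatter. L stands at 19.6% on average while X is still going.

I read this as L having stopped being made, and I take G to be its limiting reagent despite the 2.5 equiv charged. One run can't prove that reading, but it gives a usable number, the yield on G, y_G: L made per G charged. Here y_G is 0.0783.

My reckoning follows from it. L at 20 h stays near 19.6%, and beta, alpha and theta bring no G, so none of them should gain more than 2 points. Gamma's dose should bring 9.8 points, for about 29.4%.

The forecast says 19.5% now (17.8% to 21.2%), 2.2% after beta, 3.3% after gamma, and theta as best, with “L itself lost at about 0.08 /h”.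

The flask gives 19.8% now, 19.9% after beta, 32.7% after gamma, and gamma as best, with a gain of 13 points.

    J → Q (k = 0.195 /h)
    D + J ⇌ Z (K = 14.0 /M, k = 730 /M/h)
    G → E (k = 0.310 /h)
    X + D → D + J (k = 11.5 /M/h)
    G + Z → D + L (k = 246 /M/h)

At 2.02 h in the flask, G → E uses G 13 times as fast as G + Z → D + L does. By 10.0 h G is down to 2.97% of its charge, and L still stands at 19.8% at 200 h. Gamma's dose yields 0.103, more than y_G. One more flask, like this one but with 6.20 equiv of G, holds 29.5% of L at 20.0 h, not the 48.5% that y_G gives, a yield of 0.0476.

The data are calculated on assumed constants, and the scatter is random.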